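Temperature is the one setting that separates flask oak, at 55 °C, from flask alder, at 35 °C; both hold the same charges of G and E and are read after 2.5 min.

| flask | G | E | temperature | remark | time |
|---|---|---|---|---|---|
| west | 0.15 M | 0.36 M | 30 °C | run made earlier |  |
| south-west | 0.60 M | 0.36 M | 45 °C | run made earlier |  |
| south-east | 0.30 M | 0.18 M | 30 °C | run made earlier |  |
| oak | 0.30 M | 0.360 M | 55 °C |  | 2.5 min |
| alder | 0.30 M | 0.360 M | 35 °C |  | 2.5 min |

- west (time / min: D / %): 0.500: 24; 1.33: 28; 2.50: 32; 3.00: 35; 5.00: 36; 6.00: 39
- south-west (time / min: D / %): 0.500: 21; 1.00: 17; 1.50: 18; 2.00: 18; 2.50: 22; 3.00: 20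
- south-east (time / min: D / %): 1.33: 22; 3.00: 21; 5.00: 27; 6.00: 23

(standard deviation of a reading: 2 percentage points)

- the numbers in the tables scatter with a standard deviation of 2 percentage points
- what may be going on: G + E -> D; G + 2 E -> X; 2 E -> J

* the flask with the highest amount of D, in percent of the G charged ("all alike" if they lie within 1.5 percentage points) (oak / alder / all alike)
* final D, as a percentage of the G charged, in oak
* final D, as a percentage of the G charged, in alder

G takes one E to give D and two E to give X, while two E together go to J, so E pays for each step. In the south-west run at 45 °C, D reads 21 % after 0.500 min and 20 % after 3.00 min, flat within the scatter of 2 percentage points, and E, charged at less than G, is the limiting reagent there. The bench rule is to freeze the E yield, the D formed per E charged, which that last reading puts at 33.3 %. D in percent of the G charged is then this yield times the ratio of E charged to G charged, which is 1.20 in oak, so a finished oak should hold 40.0 %.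

The west run marks the border. Its ratio of E to G is 2.40, and there the rule gives 80.0 % where the last reading is 39 %, about half. That run is also colder and still climbing, so the ratio is not the one difference, but the frozen yield does not hold there, and 40.0 % stands on the high side for oak.

Both flasks are read at the same time, but alder is colder and may still be climbing then. The west run at 30 °C goes from 32 % at 2.50 min to 39 % at 6.00 min, so alder, read at 2.5 min, is cut in that proportion to 32.8 %. Oak, hotter than the flat south-west run, is taken as finished, and this reckoning puts oak ahead of alder. The forecast differs: it names alder, with 17 % in oak and 26 % in alder, “suggesting heat favours waste”.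

The flask with more D is oak, at 35.8 % against 30.9 % in alder. At 25.0 min alder holds 32.2 % and oak 35.8 %, so a gap of 3.6 points remains of the 4.9 points at 2.5 min.

    G + E → D (k = 0.120 L mol⁻¹ s⁻¹, Ea = 51.0 kJ mol⁻¹)
    G + 2 E → X (k = 1.00 L² mol⁻² s⁻¹, Ea = 42.0 kJ mol⁻¹)
    2 E → J (k = 0.0720 L mol⁻¹ s⁻¹, Ea = 47.0 kJ mol⁻¹)
    (constants at 35 °C)

The E yield of oak comes to 29.8 %, a little less than the frozen 33.3 %. Frozen at 33.3 %, the yield gives 10.0 % of the G charged for a flask like oak with 1.2 M of G, and that flask holds 10.5 %.

The earlier runs and the new flask are calculated from invented constants; noise was put on by code.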